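**Plan**
- Retrosynthesis: both C–CH2OH bonds (C3–C and C4–C) of the oxolane are cut together back to the C3=C4 alkene of a (2S,5S)-2,5-diaryl-2,5-dihydrofuran. That alkene is cut by metathesis, and the two benzylic C–O bonds by allylic substitution, back to an O-benzylconiferyl carbonate made from ferulic acid.
- Forward: ferulic acid → allylic tert-butyl carbonate 5 → (S)-allylic alcohol 7 → bis-allylic ether 10 (second molecule of 5) → dihydrofuran 11 by metathesis (the only ring closure) → syn bis-methoxycarbonylation → ester reduction → debenzylation.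
- Enabling feature: in the ring O1–C2–C3–C4–C5 with trans aryl groups at C2 and C5, a twofold axis runs through O1 and the midpoint of C3=C4. The two alkene faces are therefore homotopic, and syn delivery of two carbons can only give the C3/C4-cis pattern of the target (C3 substituent cis to the C2 aryl, C4 substituent trans to the C5 aryl).
- Stereochemistry: C2 and C5 come from the same Ir–phosphoramidite catalyst (steps 4 and 5); C3 and C4 come from the syn addition in step 7.

Key step: step 7

Assumption: with [Ir(cod)Cl]2 the (Sa,Sc,Sc)-binaphthol-derived N,N-bis(1-phenylethyl)phosphoramidite (ligand L) is taken to deliver O-nucleophiles to the Si face of the aryl-bearing allyl terminus, as with cinnamyl carbonates, giving (S)-branched products. The configuration of 7 is to be checked before step 5, and the mirror-image ligand used in steps 4 and 5 if it proves opposite.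

**Step 1**
Reactants: 1 ferulic acid; 2 benzyl bromide
Product: 3 benzyl (E)-3-(4-benzyloxy-3-methoxyphenyl)prop-2-enoate
Conditions: BnBr (2.3 equiv), K2CO3 (3 equiv), DMF, 60 °C
Reagents that add atoms: benzyl bromide 2, BrCc1ccccc1
Why: Williamson-type SN2 alkylation of both the phenoxide and the carboxylate by benzyl bromide under carbonate base protects the phenol and esterifies the acid in one operation.

**Step 2**
Reactants: 3 benzyl (E)-3-(4-benzyloxy-3-methoxyphenyl)prop-2-enoate
Product: 4 (E)-3-(4-benzyloxy-3-methoxyphenyl)prop-2-en-1-ol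
Conditions: i-Bu2AlH (3 equiv), CH2Cl2, −78 °C to 0 °C
Reagents that add atoms: none
Why: 1,2-Reduction of the α,β-unsaturated ester by i-Bu2AlH at low temperature gives the (E)-allylic alcohol and leaves the alkene and the aryl benzyl ether intact.

**Step 3**
Reactants: 4 (E)-3-(4-benzyloxy-3-methoxyphenyl)prop-2-en-1-ol
Product: 5 tert-butyl (E)-3-(4-benzyloxy-3-methoxyphenyl)prop-2-en-1-yl carbonate
Conditions: Boc2O (1.3 equiv), Bu4NHSO4 (cat.), 30% aq NaOH, CH2Cl2, 0 °C to rt
Reagents that add atoms: di-tert-butyl dicarbonate, CC(C)(C)OC(=O)OC(=O)OC(C)(C)C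
Why: Phase-transfer O-acylation of the primary allylic alcohol with Boc2O (carbonate formation) gives the allylic tert-butyl carbonate, chosen over a methyl carbonate because the tert-butoxide it releases on ionisation is too hindered to compete as a nucleophile in steps 4 and 5.

**Step 4**
Reactants: 5 tert-butyl (E)-3-(4-benzyloxy-3-methoxyphenyl)prop-2-en-1-yl carbonate
Product: 7 (S)-1-(4-benzyloxy-3-methoxyphenyl)prop-2-en-1-ol, via triethylsilyl ether 6 (not isolated)
Conditions: Et3SiOK (2 equiv), [Ir(cod)Cl]2 (2 mol%), (Sa,Sc,Sc)-L (4 mol%), CH2Cl2, rt; then Bu4NF, THF, 0 °C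
Reagents that add atoms: potassium triethylsilanolate, CC[Si]([O-])(CC)CC.[K+]
Why: Iridium-catalysed asymmetric allylic substitution with a silanolate as hydroxide surrogate: the cyclometallated Ir–phosphoramidite allyl complex is attacked at the aryl-bearing terminus on the face dictated by the ligand, which sets the (S) stereocentre, and fluoride then cleaves the Si–O bond without touching the benzyl ether.

**Step 5**
Reactants: 7 (S)-1-(4-benzyloxy-3-methoxyphenyl)prop-2-en-1-ol; 5 tert-butyl (E)-3-(4-benzyloxy-3-methoxyphenyl)prop-2-en-1-yl carbonate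
Product: 10 bis[(S)-1-(4-benzyloxy-3-methoxyphenyl)prop-2-en-1-yl] ether, via lithium alkoxide 8 (not isolated), via copper alkoxide 9 (not isolated)
Conditions: 7 (1.3 equiv), n-BuLi, THF, 0 °C; CuI (copper iodide), rt; then 5, [Ir(cod)Cl]2 (2 mol%), (Sa,Sc,Sc)-L (4 mol%), THF, rt
Reagents that add atoms: none
Why: Iridium-catalysed allylic etherification with a soft copper alkoxide: the alkoxide oxygen of 9 attacks the aryl-bearing allyl terminus of the complex derived from 5 under the same ligand control, so the new benzylic centre is again (S) by catalyst control while the centre already present in 7 is not involved in bond breaking.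

**Step 6**
Reactants: 10 bis[(S)-1-(4-benzyloxy-3-methoxyphenyl)prop-2-en-1-yl] ether
Product: 11 (2S,5S)-2,5-bis(4-benzyloxy-3-methoxyphenyl)-2,5-dihydrofuran
Conditions: second-generation Grubbs catalyst, RuCl2(=CHPh)(PCy3)(H2IMes) (3 mol%), CH2Cl2, 40 °C
Reagents that add atoms: none
Why: Ring-closing olefin metathesis of the two terminal vinyl groups closes the five-membered ring with loss of ethylene, an entropically driven closure that leaves both benzylic stereocentres untouched.

**Step 7**
Reactants: 11 (2S,5S)-2,5-bis(4-benzyloxy-3-methoxyphenyl)-2,5-dihydrofuran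
Product: 12 dimethyl (2S,3R,4S,5S)-2,5-bis(4-benzyloxy-3-methoxyphenyl)oxolane-3,4-dicarboxylate
Conditions: PdCl2 (10 mol%), CuCl2 (3 equiv), NaOAc (3 equiv), CO (3 atm), MeOH/THF 3:1, 20 °C
Reagents that add atoms: carbon monoxide, [C-]#[O+]; methanol, CO
Why: ClPd–CO2Me, formed from PdCl2, CO and methanol, adds syn across C3=C4, the resulting alkylpalladium inserts CO with retention and the acylpalladium is methanolysed, releasing zerovalent palladium that CuCl2 returns to divalent palladium. The closest known reaction type is the Pd/Cu oxidative bis-alkoxycarbonylation of cyclopentene-type cis-alkenes to cis-1,2-diesters. No ring is closed; both new bonds are exocyclic C–C bonds. The new stereocentres C3 and C4 are fixed relative to each other by the suprafacial insertion and relative to C2 and C5 by the twofold axis through O1 and the C3=C4 midpoint, which makes the faces homotopic, so either face and either regiochemistry of the first insertion leads to the same diester with the C3 ester cis to the C2 aryl and the C4 ester trans to the C5 aryl. The step needs only syn delivery and a CO insertion that outruns β-hydride elimination and ionisation of the benzylic C–O bonds; CO pressure, ambient temperature and the acetate buffer for the HCl produced on CuCl2 turnover are meant to secure this.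

**Step 8**
Reactants: 12 dimethyl (2S,3R,4S,5S)-2,5-bis(4-benzyloxy-3-methoxyphenyl)oxolane-3,4-dicarboxylate
Product: 13 [(2S,3S,4R,5S)-2,5-bis(4-benzyloxy-3-methoxyphenyl)oxolane-3,4-diyl]dimethanol
Conditions: LiAlH4 (3 equiv), THF, 0 °C
Reagents that add atoms: none
Why: Hydride reduction of both methyl esters to primary alcohols by LiAlH4, fast enough at 0 °C that the α-stereocentres C3 and C4 should not epimerise and without effect on the benzyl ethers or the ring ether.

**Step 9**
Reactants: 13 [(2S,3S,4R,5S)-2,5-bis(4-benzyloxy-3-methoxyphenyl)oxolane-3,4-diyl]dimethanol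
Product: 14 4,4'-[(2S,3S,4R,5S)-3,4-bis(hydroxymethyl)oxolane-2,5-diyl]bis(2-methoxyphenol)
Conditions: H2 (1 atm), 10% Pd/C, EtOAc/MeOH, rt
Reagents that add atoms: none
Why: Catalytic hydrogenolysis cleaves the two aryl benzyl ethers, which react far faster than the dialkyl benzylic C–O bonds of the oxolane under neutral conditions at atmospheric pressure, so no stereocentre is affected.

**Compound list**
1 | ferulic acid, (E)-3-(4-hydroxy-3-methoxyphenyl)prop-2-enoic acid | COc1cc(/C=C/C(=O)O)ccc1O | starting material
2 | benzyl bromide | BrCc1ccccc1 | starting material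
3 | benzyl (E)-3-(4-benzyloxy-3-methoxyphenyl)prop-2-enoate | COc1cc(/C=C/C(=O)OCc2ccccc2)ccc1OCc1ccccc1 | intermediate
4 | (E)-3-(4-benzyloxy-3-methoxyphenyl)prop-2-en-1-ol | COc1cc(/C=C/CO)ccc1OCc1ccccc1 | intermediate
5 | tert-butyl (E)-3-(4-benzyloxy-3-methoxyphenyl)prop-2-en-1-yl carbonate | COc1cc(/C=C/COC(=O)OC(C)(C)C)ccc1OCc1ccccc1 | intermediate
6 | (S)-[1-(4-benzyloxy-3-methoxyphenyl)prop-2-en-1-yloxy]triethylsilane (not isolated) | C=C[C@H](O[Si](CC)(CC)CC)c1ccc(OCc2ccccc2)c(OC)c1 | intermediate
7 | (S)-1-(4-benzyloxy-3-methoxyphenyl)prop-2-en-1-ol | C=C[C@H](O)c1ccc(OCc2ccccc2)c(OC)c1 | intermediate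
8 | lithium (S)-1-(4-benzyloxy-3-methoxyphenyl)prop-2-en-1-olate (not isolated) | C=C[C@H]([O-])c1ccc(OCc2ccccc2)c(OC)c1.[Li+] | intermediate
9 | copper (S)-1-(4-benzyloxy-3-methoxyphenyl)prop-2-en-1-olate, monovalent copper (not isolated) | C=C[C@H](O[Cu])c1ccc(OCc2ccccc2)c(OC)c1 | intermediate
10 | bis[(S)-1-(4-benzyloxy-3-methoxyphenyl)prop-2-en-1-yl] ether | C=C[C@H](O[C@@H](C=C)c1ccc(OCc2ccccc2)c(OC)c1)c1ccc(OCc2ccccc2)c(OC)c1 | intermediate
11 | (2S,5S)-2,5-bis(4-benzyloxy-3-methoxyphenyl)-2,5-dihydrofuran | COc1cc([C@H]2O[C@H](c3ccc(OCc4ccccc4)c(OC)c3)C=C2)ccc1OCc1ccccc1 | intermediate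
12 | dimethyl (2S,3R,4S,5S)-2,5-bis(4-benzyloxy-3-methoxyphenyl)oxolane-3,4-dicarboxylate (aryls trans, esters cis, C3 ester cis to C2 aryl) | COc1cc([C@H]2O[C@H](c3ccc(OCc4ccccc4)c(OC)c3)[C@@H](C(=O)OC)[C@H]2C(=O)OC)ccc1OCc1ccccc1 | intermediate
13 | [(2S,3S,4R,5S)-2,5-bis(4-benzyloxy-3-methoxyphenyl)oxolane-3,4-diyl]dimethanol | COc1cc([C@H]2O[C@H](c3ccc(OCc4ccccc4)c(OC)c3)[C@@H](CO)[C@H]2CO)ccc1OCc1ccccc1 | intermediate
14 | 4,4'-[(2S,3S,4R,5S)-3,4-bis(hydroxymethyl)oxolane-2,5-diyl]bis(2-methoxyphenol) | COc1cc([C@H]2O[C@H](c3ccc(O)c(OC)c3)[C@@H](CO)[C@H]2CO)ccc1O | target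

**Step count**
Total steps: 9. Longest linear sequence: 9 steps (1 to 14); carbonate 5 is used twice, as substrate in step 4 and as electrophile in step 5.

**Steps most likely to fail**

Step 7. What may go wrong: the doubly benzylic, allylic C–O bonds of 11 may ionise under the acid and Lewis-acidic copper and palladium chlorides, leading to methanolysis or epimerisation at C2/C5. The alkylpalladium may also undergo β-hydride elimination toward C5 before CO insertion, or the ring may be dehydrogenated to the 2,5-diarylfuran. The fallback replaces the carbonylation by a neutral syn diboration and sets out from 11. B2pin2 with Pt(dba)3 (zerovalent platinum) in toluene at 60 °C should add both boron atoms to one of the homotopic faces and give (2S,3R,4S,5S)-2,5-bis(4-benzyloxy-3-methoxyphenyl)-3,4-bis(4,4,5,5-tetramethyl-1,3,2-dioxaborolan-2-yl)oxolane F1. Double Matteson homologation with LiCH2Cl (BrCH2Cl, n-BuLi, THF, −78 °C to rt), in which each carbon migrates with retention, would give the 3,4-bis(pinacolborylmethyl)oxolane F2. Oxidation with NaOH/H2O2 in THF/water then gives diol 13, where the route is rejoined before step 9; step 8 is not needed.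

Step 5. What may go wrong: loss of branched regioselectivity and of diastereocontrol if the electron-rich aryl-allyl iridium complex isomerises or the branched ether re-ionises, and competing attack by the released tert-butoxide. The fallback makes the ether stereospecifically and not under catalyst control, and sets out from 7. Part of 7 is converted with LiN(SiMe3)2 and Boc2O (THF, −78 °C) into (S)-tert-butyl 1-(4-benzyloxy-3-methoxyphenyl)prop-2-en-1-yl carbonate F3. This is coupled with copper alkoxide 9 (from the remaining 7) under RhCl(PPh3)3/P(OMe)3 catalysis in THF at 0 °C. Rhodium-catalysed allylic etherification of branched carbonates is expected to proceed with net retention through a configurationally stable enyl intermediate, so both stereocentres derive from 7. The product is ether 10, where the route is rejoined at step 6.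

Step 4. What may go wrong: incomplete enantiocontrol or branched/linear selectivity with the electron-rich cinnamyl system, and racemisation of the product by re-ionisation. The fallback obtains the alcohol by resolution and sets out from benzyl bromide 2. O-Benzylation of vanillin (K2CO3, DMF) gives 4-benzyloxy-3-methoxybenzaldehyde F4. Addition of CH2=CHMgBr (THF, −78 °C to 0 °C) gives racemic 1-(4-benzyloxy-3-methoxyphenyl)prop-2-en-1-ol F5. Lipase-mediated kinetic resolution (Burkholderia cepacia lipase, vinyl acetate, MTBE, rt, run past half conversion) is expected, by the usual empirical selectivity for secondary alcohols, to acylate the (R)-enantiomer to (R)-1-(4-benzyloxy-3-methoxyphenyl)prop-2-en-1-yl acetate F6 and leave the (S)-alcohol. After chromatographic separation this is 7, where the route is rejoined at step 5; carbonate 5 is still made by steps 1 to 3 for use in step 5.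

**Further compounds**
F1 | step 7 | (2S,3R,4S,5S)-2,5-bis(4-benzyloxy-3-methoxyphenyl)-3,4-bis(4,4,5,5-tetramethyl-1,3,2-dioxaborolan-2-yl)oxolane | COc1cc([C@H]2O[C@H](c3ccc(OCc4ccccc4)c(OC)c3)[C@@H](B5OC(C)(C)C(C)(C)O5)[C@H]2B6OC(C)(C)C(C)(C)O6)ccc1OCc1ccccc1
F2 | step 7 | (2S,3R,4S,5S)-2,5-bis(4-benzyloxy-3-methoxyphenyl)-3,4-bis[(4,4,5,5-tetramethyl-1,3,2-dioxaborolan-2-yl)methyl]oxolane | COc1cc([C@H]2O[C@H](c3ccc(OCc4ccccc4)c(OC)c3)[C@@H](CB5OC(C)(C)C(C)(C)O5)[C@H]2CB6OC(C)(C)C(C)(C)O6)ccc1OCc1ccccc1
F3 | step 5 | (S)-tert-butyl 1-(4-benzyloxy-3-methoxyphenyl)prop-2-en-1-yl carbonate | C=C[C@H](OC(=O)OC(C)(C)C)c1ccc(OCc2ccccc2)c(OC)c1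
F4 | step 4 | 4-benzyloxy-3-methoxybenzaldehyde | COc1cc(C=O)ccc1OCc1ccccc1
F5 | step 4 | racemic 1-(4-benzyloxy-3-methoxyphenyl)prop-2-en-1-ol | C=CC(O)c1ccc(OCc2ccccc2)c(OC)c1
F6 | step 4 | (R)-1-(4-benzyloxy-3-methoxyphenyl)prop-2-en-1-yl acetate | C=C[C@@H](OC(C)=O)c1ccc(OCc2ccccc2)c(OC)c1
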